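Ring A is cut at C1–C6 and C4–C5. The arc C1–C2(Br)–C3(Br)–C4(H), together with the oxygen on C1, is a latent 3,4-dibromofuran. C5(Br)–C6(OAr) is an alkyne bearing bromine and the ring B phenoxy group. One operation, a pressure-driven [4+2] cycloaddition followed by acid-catalysed opening of the resulting oxygen bridge, assembles the whole pentasubstituted ring A. It leaves C4, para to the hydroxyl, unbrominated, a pattern that direct bromination of a phenol does not give. The precursor is 2,4-dibromo-1-[(bromoethynyl)oxy]benzene, reached in two steps from 2,4-dibromophenol and tribromoethylene. Its partner, the C2v-symmetric furan, is purchased.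

Key step: step 3

Remark on the chemistry: ring A is numbered C1 (OH), C2 (Br), C3 (Br), C4 (H), C5 (Br), C6 (OAr), and ring B is the 2,4-dibromophenyl group. The target has no stereocentre. The bicyclic adduct is assumed to form as a racemate, and its SMILES shows one enantiomer.

Step 1
Reactants: 1 2,4-dibromophenol; 2 tribromoethylene
Product: 4 (E)-2,4-dibromo-1-[(1,2-dibromoethenyl)oxy]benzene, via dibromoacetylene 3 (not isolated)
Conditions: K2CO3 (2 equiv), DMF, Ar, slow addition of 2 (1.5 equiv), 23 → 50 °C
Reagents that add atoms: none
Why: Carbonate removes HBr from 2 to feed a low stationary concentration of 3, the phenoxide of 1 adds to it in anti fashion and the vinyl anion is protonated, which is the elimination–addition O-vinylation of phenols long used with trihaloethylenes, so the E-alkene (bromines trans) is expected and the weak base stops before a second elimination.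

Step 2
Reactants: 4 (E)-2,4-dibromo-1-[(1,2-dibromoethenyl)oxy]benzene
Product: 5 2,4-dibromo-1-[(bromoethynyl)oxy]benzene
Conditions: KN(SiMe3)2 (1.1 equiv), THF, −78 → −20 °C; cold work-up, short basic alumina plug, used at once
Reagents that add atoms: none
Why: Deprotonation of the acidic vinyl C–H and loss of bromide from the oxygen-bearing carbon (E1cB-type dehydrobromination of a 1,2-dihalovinyl ether, the established way to haloalkynyl ethers, with a Fritsch–Buttenberg–Wiechell shift of the α-bromo carbenoid converging on the same alkyne) should give 5, and the hindered silylamide is chosen because an alkyllithium would exchange the ring B bromines.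

Step 3
Reactants: 5 2,4-dibromo-1-[(bromoethynyl)oxy]benzene; 6 3,4-dibromofuran
Product: 8 2,3,5-tribromo-6-(2,4-dibromophenoxy)phenol (target), via oxanorbornadiene adduct 7 (not isolated)
Conditions: 6 (3 equiv), BHT (1 mol %), CH2Cl2, 15 kbar, 40 °C; decompress, concentrate; TfOH (10 mol %), dry CH2Cl2, −20 → 23 °C
Reagents that add atoms: none
Why: Proposed new method: the α-carbons of furan 6 and the two sp carbons of 5 combine in a concerted, suprafacial Diels–Alder reaction that forms C1–C6 and C4–C5 together and closes ring A as a six-membered carbocycle in intermolecular [4+2] mode, the furan oxygen being left as the C1–O–C4 bridge of 7-oxanorbornadiene 7. The closest known reaction type is the furan–alkyne Diels–Alder reaction followed by acid isomerisation of the 7-oxanorbornadiene to a phenol, which is established only for acceptor-substituted alkynes; as 5 has no acceptor, the large negative activation volume of the cycloaddition is used (15 kbar) instead of heat, which would invite the retro-reaction that expels dibromoacetylene from 7. Reactivity is argued from the release of the electronegative oxygen and bromine substituents from sp to sp2 carbon, from the weak donor power of the electron-poor 2,4-dibromophenoxy group, and from the fact that 6 is a known diene in cycloadditions. No regiochemical issue arises in the cycloaddition because 6 is symmetric, and the two bridgehead stereocentres of 7 (C1 and C4) are tied to one relative configuration by the oxygen bridge, form as a racemate and vanish on aromatisation. The selectivity that matters is the direction of bridge opening: protonation of the bridge oxygen and heterolysis of C4–O gives a cyclohexadienyl cation with charge on C2, C4 and C6, where the aryloxy oxygen on C6 stabilises it as an oxocarbenium ion, whereas heterolysis of C1–O would spread charge only over C1, C3 and C5 without such help. Loss of the proton from C1 then aromatises ring A with the hydroxyl on C1 next to the ether, regenerates the acid and is irreversible, while the absence of water protects the bromo enol ether of 7 from hydrolysis.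

Compound list
1 | 2,4-dibromophenol | Oc1ccc(Br)cc1Br | starting material
2 | tribromoethylene | BrC=C(Br)Br | starting material
3 | dibromoacetylene (formed and consumed in the flask) | BrC#CBr | intermediate
4 | (E)-2,4-dibromo-1-[(1,2-dibromoethenyl)oxy]benzene | Br/C=C(/Br)Oc1ccc(Br)cc1Br | intermediate
5 | 2,4-dibromo-1-[(bromoethynyl)oxy]benzene | BrC#COc1ccc(Br)cc1Br | intermediate
6 | 3,4-dibromofuran | Brc1cocc1Br | starting material
7 | rac-(1S,4R)-2,3,5-tribromo-6-(2,4-dibromophenoxy)-7-oxabicyclo[2.2.1]hepta-2,5-diene (racemate, one enantiomer drawn) | O1[C@@H]2C(Br)=C(Br)[C@H]1C(Br)=C2Oc3ccc(Br)cc3Br | intermediate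
8 | 2,3,5-tribromo-6-(2,4-dibromophenoxy)phenol | Oc1c(Br)c(Br)cc(Br)c1Oc1ccc(Br)cc1Br | target

Total step count: 3
Longest linear sequence: 3 (1 → 4 → 5 → 8)

Steps most likely to fail

Risk 1, step 3. Even under pressure the cycloaddition may stay slower than self-oligomerisation of the haloalkynyl ether. The acid stage may also lose material through hydrolysis of the enol ether or opening of the bridge in the wrong direction. The fallback gives up the cycloaddition and uses known aromatic chemistry, setting out from 1 and coming back at 8.
- Nucleophilic aromatic substitution of commercial 3,5-dibromo-2-fluorobenzaldehyde (O=Cc1cc(Br)cc(Br)c1F) by 1 (K2CO3, DMF, 90 °C) should give 3,5-dibromo-2-(2,4-dibromophenoxy)benzaldehyde F1.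
- Baeyer–Villiger oxidation (mCPBA, CH2Cl2) should give 3,5-dibromo-2-(2,4-dibromophenoxy)phenyl formate F2.
- Methanolysis of that formate (catalytic K2CO3, MeOH) should give 3,5-dibromo-2-(2,4-dibromophenoxy)phenol F3.
- Ortho-selective monobromination (NBS, catalytic iPr2NH, CH2Cl2, 0 °C) should enter the open position next to the hydroxyl, because the para position is flanked by two bromines, and give 8.

Risk 2, step 2. The vinyl carbanion lies anti to the aryloxy group. Ejection of phenoxide, the reverse of the addition, may therefore outrun syn loss of bromide. The product may also oligomerise on concentration. The fallback replaces elimination by a reduction and re-bromination sequence, setting out from 4 and coming back at 5.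
- Reductive anti-debromination of the trans-dibromide with activated Zn dust in THF should give 2,4-dibromo-1-(ethynyloxy)benzene F4.
- Electrophilic bromination of its terminal C–H (NBS, catalytic AgNO3, acetone, 0 °C) should give 5.

Risk 3, step 1.
- The phenoxide may attack bromine instead of carbon of the dihaloalkyne.
- A second elimination–addition may lead on to a ketene acetal.
- The air-sensitive, explosive dibromoacetylene may decompose before capture, so it is never isolated and the flask is kept under argon.

The fallback avoids the dihaloalkyne entirely, setting out from 1 and coming back at 5.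
- O-formylation with acetic formic anhydride should give 2,4-dibromophenyl formate F5.
- Corey–Fuchs-type dibromomethylenation (CBr4, PPh3, Zn dust, CH2Cl2) should give 2,4-dibromo-1-[(2,2-dibromoethenyl)oxy]benzene F6.
- The vinyl hydrogen of that ether has a bromine anti to it, so a plain E2 elimination (KOtBu, THF, −78 °C) should give 5.

Further compounds
F1 | step 3 | 3,5-dibromo-2-(2,4-dibromophenoxy)benzaldehyde | O=Cc1cc(Br)cc(Br)c1Oc1ccc(Br)cc1Br
F2 | step 3 | 3,5-dibromo-2-(2,4-dibromophenoxy)phenyl formate | O=COc1cc(Br)cc(Br)c1Oc1ccc(Br)cc1Br
F3 | step 3 | 3,5-dibromo-2-(2,4-dibromophenoxy)phenol | Oc1cc(Br)cc(Br)c1Oc1ccc(Br)cc1Br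
F4 | step 2 | 2,4-dibromo-1-(ethynyloxy)benzene | C#COc1ccc(Br)cc1Br
F5 | step 1 | 2,4-dibromophenyl formate | O=COc1ccc(Br)cc1Br
F6 | step 1 | 2,4-dibromo-1-[(2,2-dibromoethenyl)oxy]benzene | BrC(Br)=COc1ccc(Br)cc1Br
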